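**Strategy.** Positions follow the eremophilane numbering of the target (decalin C1–C10, side chain C11–C13, methyls C14 on C5 and C15 on C4). Ring A carries three contiguous cis centres: C3–O, C4–Me and quaternary C5–Me. They are set by an inverse-demand Diels–Alder reaction between a chiral (Z)-prop-1-enyl ether (C3=C4) and the masked o-benzoquinone of 2-methoxy-3-methylphenol. Its C2=C1–C10=C5 diene is locked s-cis, and its C6 and C7 are ring B carbons. The C2–C3 and C4–C5 bonds form together, giving a bicyclo[2.2.2]octenone. A later anionic oxy-Cope rearrangement severs C2–C7 and joins C9–C10, turning this skeleton into the cis-decalin.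

Key step: step 3

Remark: 2-methoxy-3-methylphenol and (R)-1-(2,4,6-triisopropylphenyl)ethanol are taken to be catalogue compounds.
Remark: C6 in compounds 8 and 11–15 is a transient stereocentre, drawn as the expected major epimer; either epimer gives 16.

**Step 1**
Reactants: 1 (R)-1-(2,4,6-triisopropylphenyl)ethanol; 2 allyl bromide
Product: 3 allyl (R)-1-(2,4,6-triisopropylphenyl)ethyl ether
Conditions: KH, THF, 0 °C; then 2, Bu4NI (cat.), rt
Reagents that add atoms: none
Why: Williamson etherification of the potassium alkoxide; no bond to the carbinol stereocentre is broken, so its R configuration is kept.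

**Step 2**
Reactants: 3 allyl (R)-1-(2,4,6-triisopropylphenyl)ethyl ether
Product: 4 (Z)-prop-1-enyl (R)-1-(2,4,6-triisopropylphenyl)ethyl ether
Conditions: KOt-Bu (0.2 equiv), DMSO, 60 °C
Reagents that add atoms: none
Why: Base-mediated allyl-to-propenyl ether isomerisation; the potassium-chelated cis-oxyallyl anion is reprotonated at the terminus, which should give the Z enol ether, and no stereocentre is formed.

**Step 3**
Reactants: 4 (Z)-prop-1-enyl (R)-1-(2,4,6-triisopropylphenyl)ethyl ether; 5 2-methoxy-3-methylphenol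
Product: 7 bicyclo[2.2.2]octenone adduct, via masked o-benzoquinone 6 (not isolated)
Conditions: PhI(OAc)2 (1.1 equiv), 4 (2.5 equiv), MeOH, 50 °C, 5 added over 8 h; excess 4 recovered
Reagents that add atoms: methanol, CO
Why: PhI(OAc)2 in methanol dearomatises 5 to the 6,6-dimethoxy-5-methylcyclohexa-2,4-dienone 6, whose electron-poor diene C2=C1–C10=C5 is trapped by the electron-rich enol ether 4 in a concerted, asynchronous inverse-electron-demand [4+2] cycloaddition, the known Diels–Alder reaction of masked o-benzoquinones with enol ethers. The cycloaddition closes the cyclohexene that becomes ring A (C2–C3 and C4–C5 bonds, suprafacial on both partners) and with it the second six-membered ring of the bicyclo[2.2.2]octenone, bridged by C6 and C7. C3 and C4 come out cis because the Z geometry of 4 is retained; C5 is set relative to them by the endo transition state (alkoxy group under the diene, anti to the C6–C7 bridge), which puts the 3-alkoxy, 4-methyl and 5-methyl groups on one face of ring A, and the bridgehead C2 follows from the bicyclic constraint. The absolute sense comes from the auxiliary: in the s-trans conformer of 4 with the carbinol C–H eclipsing the vinyl C–O bond, the triisopropylphenyl group covers one face, so the dienone should add to the other and give 3R,4R (target numbering). The step needs regiocontrol (C4 to C5, C3 to C2), which polarity matching secures: the nucleophilic β-carbon of the enol ether (C4) bonds to the electrophilic δ-carbon of the dienone (C5). Slow addition of 5 keeps 6 dilute so that cycloaddition outruns its dimerisation, which the 5-methyl group also retards.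

**Step 4**
Reactants: 7 bicyclo[2.2.2]octenone adduct
Product: 8 mono-methoxy bicyclic ketone
Conditions: SmI2 (2.2 equiv), THF/MeOH, −78 °C
Reagents that add atoms: none
Why: Reductive cleavage of an α-alkoxy ketone by SmI2; the ketyl expels one methoxide, methanol protonates the samarium enolate from the open etheno face (transient C6 centre), and limiting reductant at low temperature should stop at the mono-ether because the ketal carbon loses its first methoxy group faster than the second.

**Step 5**
Reactants: 8 mono-methoxy bicyclic ketone; 9 ethyl vinyl ether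
Product: 11 ethoxyvinyl carbinol, via 1-ethoxyvinyllithium 10 (not isolated)
Conditions: 9, t-BuLi, THF, −78 → 0 °C; then 8, −78 °C; aq. NH4Cl
Reagents that add atoms: none
Why: 1,2-Addition of an α-alkoxyvinyllithium to the ketone; attack should come from the face of C7 next to the C1=C10 etheno bridge, which is less hindered than the face flanked by the substituted C3–C4 bridge and the 6-methoxy group, so the ethoxyvinyl group ends syn to the alkene as the next step requires.

**Step 6**
Reactants: 11 ethoxyvinyl carbinol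
Product: 14 cis-decalin enol triflate, via potassium alkoxide 12 (not isolated), via potassium enolate 13 (not isolated)
Conditions: KH, 18-crown-6, THF, 0 °C → rt; then PhNTf2, −78 → 0 °C
Reagents that add atoms: N-phenylbis(trifluoromethanesulfonimide), O=S(=O)(N(c1ccccc1)S(=O)(=O)C(F)(F)F)C(F)(F)F
Why: Anionic oxy-Cope rearrangement; the boat [3,3] shift enforced by the bicycle breaks C2–C7 and forms C9–C10 on the face of C10 that carried the C6–C7 bridge, so H10 ends cis to the 5-methyl group (cis-decalin, C10 as in the target), and the regiodefined C7 enolate is O-sulfonylated by PhNTf2.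

**Step 7**
Reactants: 14 cis-decalin enol triflate
Product: 15 1,2-dihydro enol triflate
Conditions: 2-nitrobenzenesulfonohydrazide, Et3N, CH2Cl2, rt
Reagents that add atoms: none
Why: Diimide reduction; the cis-disubstituted C1=C2 bond is reduced while the tetrasubstituted, heteroatom-substituted C7=C8 bond is left alone, and no stereocentre is formed.

**Step 8**
Reactants: 15 1,2-dihydro enol triflate
Product: 16 3-hydroxy enone triflate
Conditions: TFA, H2O, CH2Cl2, 0 °C → rt
Reagents that add atoms: water, O
Why: Acid hydrolysis of the enol ether to the C8 ketone with β-elimination of methanol from C6 gives the C6=C7 enone, and the same acid cleaves the benzylic auxiliary ether by an E1 process at the benzylic carbon, so the C3–O bond and the C3 configuration are untouched.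

**Step 9**
Reactants: 16 3-hydroxy enone triflate; 17 4-benzyl-3-propanoyl-1,3-oxazolidin-2-one (whichever enantiomer gives 11R)
Product: 19 C11-coupled imide, via silyl ketene N,O-acetal 18 (not isolated)
Conditions: 17, NaN(SiMe3)2, Me3SiCl, THF, −78 °C, volatiles removed; then 16, Pd(dba)2 (5 mol %), P(t-Bu)3 (10 mol %), ZnF2 (0.5 equiv), DMF, rt → 50 °C; 18 in excess
Reagents that add atoms: none
Why: Palladium-catalysed α-alkenylation of an imide enolate (Hartwig-type coupling of a zinc-activated silyl enolate); zerovalent palladium inserts into the alkenyl C–OTf bond, the chelated Z zinc enolate transmetallates on the face opposite the 4-benzyl group (the sense of an Evans alkylation), and, with 17 of the appropriate hand, reductive elimination should set C11 as R.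

**Step 10**
Reactants: 19 C11-coupled imide
Product: 20 3-hydroxy methyl ester
Conditions: Yb(OTf)3 (10 mol %), MeOH, 50 °C
Reagents that add atoms: methanol, CO
Why: Lewis-acid-catalysed methanolysis of the N-acyloxazolidinone; chelation activates only the exocyclic imide carbonyl, and the non-basic medium should spare the epimerisable C11 centre and the enone.

**Step 11**
Reactants: 20 3-hydroxy methyl ester; 21 angelic acid
Product: 23 target angelate, via mixed anhydride 22 (not isolated)
Conditions: 21, 2,4,6-trichlorobenzoyl chloride, Et3N, toluene, rt; then 20, 75 °C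
Reagents that add atoms: none
Why: Yamaguchi-type esterification through the mixed anhydride in toluene without a nucleophilic catalyst, conditions under which angelates should not isomerise to tiglates; acylation occurs on oxygen, so C3 keeps its configuration.

**Compound list**

1 | (R)-1-(2,4,6-triisopropylphenyl)ethanol | C[C@@H](O)c1c(C(C)C)cc(C(C)C)cc1C(C)C | starting material
2 | allyl bromide (3-bromoprop-1-ene) | C=CCBr | starting material
3 | allyl (R)-1-(2,4,6-triisopropylphenyl)ethyl ether | C[C@@H](OCC=C)c1c(C(C)C)cc(C(C)C)cc1C(C)C | intermediate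
4 | (Z)-prop-1-enyl (R)-1-(2,4,6-triisopropylphenyl)ethyl ether | C/C=C\O[C@H](C)c1c(C(C)C)cc(C(C)C)cc1C(C)C | intermediate
5 | 2-methoxy-3-methylphenol | COc1c(C)cccc1O | starting material
6 | 6,6-dimethoxy-5-methylcyclohexa-2,4-dien-1-one (masked o-benzoquinone) | COC1(OC)C(C)=CC=CC1=O | intermediate
7 | 3,3-dimethoxy-4,8-dimethyl-7-[(R)-1-(2,4,6-triisopropylphenyl)ethoxy]bicyclo[2.2.2]oct-5-en-2-one; 7-alkoxy and 8-methyl cis to each other and syn to the C5=C6 bridge; bicyclic C7, C8 and C4 are C3, C4 and C5 of the target and placed as in the target | C[C@H](c1c(C(C)C)cc(C(C)C)cc1C(C)C)O[C@H]1[C@H]2C=C[C@](C)(C(OC)(OC)C2=O)[C@H]1C | intermediate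
8 | 3-methoxy-4,8-dimethyl-7-[(R)-1-(2,4,6-triisopropylphenyl)ethoxy]bicyclo[2.2.2]oct-5-en-2-one; as 7 with one methoxy group left, anti to the C5=C6 bridge | C[C@H](c1c(C(C)C)cc(C(C)C)cc1C(C)C)O[C@H]1[C@H]2C=C[C@](C)([C@@H](OC)C2=O)[C@H]1C | intermediate
9 | ethyl vinyl ether | C=COCC | starting material
10 | 1-ethoxyvinyllithium | [Li]C(=C)OCC | intermediate
11 | 2-(1-ethoxyethenyl)-3-methoxy-4,8-dimethyl-7-[(R)-1-(2,4,6-triisopropylphenyl)ethoxy]bicyclo[2.2.2]oct-5-en-2-ol; ethoxyvinyl group syn to the C5=C6 bridge | C[C@H](c1c(C(C)C)cc(C(C)C)cc1C(C)C)O[C@H]1[C@H]2C=C[C@](C)([C@@H](OC)[C@]2(O)C(OCC)=C)[C@H]1C | intermediate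
12 | potassium alkoxide of 11 | C[C@H](c1c(C(C)C)cc(C(C)C)cc1C(C)C)O[C@H]1[C@H]2C=C[C@](C)([C@@H](OC)[C@]2([O-])C(OCC)=C)[C@H]1C.[K+] | intermediate
13 | potassium C7 enolate of the cis-decalin (target numbering): 8-ethoxy-6-methoxy-4,5-dimethyl-3-[(R)-1-(2,4,6-triisopropylphenyl)ethoxy]-1,7-diene 7-olate; C3, C4, C5, C10 as in the target | C[C@H](c1c(C(C)C)cc(C(C)C)cc1C(C)C)O[C@H]1C=C[C@@H]2CC(OCC)=C([O-])[C@H](OC)[C@]2(C)[C@H]1C.[K+] | intermediate
14 | 7-trifluoromethanesulfonate of the enol of 13 (cis-decalin 1,7-diene; 8-ethoxy, 6-methoxy, 3-auxiliary ether; C3, C4, C5, C10 as in the target) | C[C@H](c1c(C(C)C)cc(C(C)C)cc1C(C)C)O[C@H]1C=C[C@@H]2CC(OCC)=C(OS(=O)(=O)C(F)(F)F)[C@H](OC)[C@]2(C)[C@H]1C | intermediate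
15 | 1,2-dihydro derivative of 14 (cis-decalin 7-ene) | C[C@H](c1c(C(C)C)cc(C(C)C)cc1C(C)C)O[C@H]1CC[C@@H]2CC(OCC)=C(OS(=O)(=O)C(F)(F)F)[C@H](OC)[C@]2(C)[C@H]1C | intermediate
16 | 3-hydroxy-4,5-dimethyl-8-oxo-cis-decal-6-en-7-yl trifluoromethanesulfonate (target numbering); 3-OH, 4-Me, 5-Me and H10 all cis | O[C@H]1CC[C@@H]2CC(=O)C(OS(=O)(=O)C(F)(F)F)=C[C@]2(C)[C@H]1C | intermediate
17 | 4-benzyl-3-propanoyl-1,3-oxazolidin-2-one (one enantiomer; oxazolidinone stereochemistry not shown in 17–19) | CCC(=O)N1C(=O)OCC1Cc1ccccc1 | starting material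
18 | (Z)-trimethylsilyl ketene N,O-acetal of 17 | C/C=C(\O[Si](C)(C)C)N1C(=O)OCC1Cc1ccccc1 | intermediate
19 | 4-benzyl-3-[(R)-2-(3-hydroxy-4,5-dimethyl-8-oxo-cis-decal-6-en-7-yl)propanoyl]-1,3-oxazolidin-2-one (ring centres as in the target) | O[C@H]1CC[C@@H]2CC(=O)C([C@@H](C)C(=O)N3C(=O)OCC3Cc3ccccc3)=C[C@]2(C)[C@H]1C | intermediate
20 | methyl (11R)-3β-hydroxy-8-oxo-10βH-eremophil-6-en-12-oate | O[C@H]1CC[C@@H]2CC(=O)C([C@@H](C)C(=O)OC)=C[C@]2(C)[C@H]1C | intermediate
21 | angelic acid, (Z)-2-methylbut-2-enoic acid | C/C=C(/C)C(=O)O | starting material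
22 | angelic 2,4,6-trichlorobenzoic anhydride | C/C=C(/C)C(=O)OC(=O)c1c(Cl)cc(Cl)cc1Cl | intermediate
23 | methyl (3S,4R,5R,10R,11R)-3-angeloyloxy-8-oxoeremophil-6-en-12-oate (CNP0323033.1) | C/C=C(/C)C(=O)O[C@H]1CC[C@@H]2CC(=O)C([C@@H](C)C(=O)OC)=C[C@]2(C)[C@H]1C | target

**Total step count:** 11
**Longest linear sequence:** 11 steps (1 and 2 through to 23; the phenol 5 enters at step 3)

**The three steps most likely to fail**

Step 3. The dienone may dimerise, or the enol ether may be methanolysed under the oxidising protic conditions, faster than the cycloaddition joins its two substituted termini. Facial discrimination by the auxiliary may also be weaker than the conformational model predicts. The fallback sets out from 5 and 4 and comes back at 8. Oxidation of 5 with PhI(OAc)2 in AcOH/CH2Cl2 at −78 °C gives the isolable racemic o-quinol acetate 6-acetoxy-6-methoxy-5-methylcyclohexa-2,4-dien-1-one F1. Heating F1 with 4 in toluene, with no oxidant and no protic solvent, should give by the same endo and regiochemical course the acetoxy adduct 3-acetoxy-3-methoxy-4,8-dimethyl-7-[(R)-1-(2,4,6-triisopropylphenyl)ethoxy]bicyclo[2.2.2]oct-5-en-2-one F2. SmI2 (2 equiv, THF/MeOH, −78 °C) then removes the α-acetoxy group, which is far more labile than methoxy, and gives 8. This fallback also replaces the stoichiometry-controlled demethoxylation of step 4.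

Step 6 (with step 5). The α-alkoxyvinyl alkoxide may revert or fragment instead of undergoing the [3,3] shift, or the α-alkoxy enolate may be sulfonylated on carbon. The fallback sets out from 8 and comes back at 16.
- Vinylmagnesium bromide (THF, −78 °C) gives the vinyl carbinol 3-methoxy-4,8-dimethyl-7-[(R)-1-(2,4,6-triisopropylphenyl)ethoxy]-2-vinylbicyclo[2.2.2]oct-5-en-2-ol F3.
- KH/18-crown-6 rearranges F3 to the potassium C7 enolate F4, which is oxidised in the flask with 2-(phenylsulfonyl)-3-phenyloxaziridine to the 8-hydroxy-7-ketone F5.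
- Diimide reduction gives the 1,2-dihydro 8-hydroxy-7-ketone F6.
- TFA/H2O converts F6 through the enediol, with loss of methanol and of the auxiliary, into the diosphenol 3,7-dihydroxy-4,5-dimethyl-cis-decal-6-en-8-one F7.
- PhNTf2/Et3N sulfonylates only the enolic hydroxyl and gives 16.

Step 9. Transmetallation at the enolisable enone triflate may be slow, or face control at C11 may be lost, so that epimer mixtures form. The fallback sets out from 16, comes back at 20 and replaces steps 9 and 10. Methyl 2-bromopropanoate and zinc give the Reformatsky reagent (1-methoxy-1-oxopropan-2-yl)zinc bromide F8. Negishi coupling of F8 with 16 (Pd(PPh3)4, THF) gives 20 together with its C11 epimer methyl (11S)-3β-hydroxy-8-oxo-10βH-eremophil-6-en-12-oate F9. The epimers are separated by preparative HPLC, and F9 is re-equilibrated at C11 with DBU and recycled.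

**Further compounds**

F1 | step 3 | 6-acetoxy-6-methoxy-5-methylcyclohexa-2,4-dien-1-one (racemic) | CC(=O)OC1(OC)C(C)=CC=CC1=O
F2 | step 3 | 3-acetoxy-3-methoxy-4,8-dimethyl-7-[(R)-1-(2,4,6-triisopropylphenyl)ethoxy]bicyclo[2.2.2]oct-5-en-2-one (either epimer at the acetoxy carbon) | C[C@H](c1c(C(C)C)cc(C(C)C)cc1C(C)C)O[C@H]1[C@H]2C=C[C@](C)(C(OC)(OC(C)=O)C2=O)[C@H]1C
F3 | step 6 | 3-methoxy-4,8-dimethyl-7-[(R)-1-(2,4,6-triisopropylphenyl)ethoxy]-2-vinylbicyclo[2.2.2]oct-5-en-2-ol (vinyl syn to the C5=C6 bridge) | C[C@H](c1c(C(C)C)cc(C(C)C)cc1C(C)C)O[C@H]1[C@H]2C=C[C@](C)([C@@H](OC)[C@]2(O)C=C)[C@H]1C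
F4 | step 6 | potassium C7 enolate of the 6-methoxy cis-decal-1-en-7-one (not isolated) | C[C@H](c1c(C(C)C)cc(C(C)C)cc1C(C)C)O[C@H]1C=C[C@@H]2CC=C([O-])[C@H](OC)[C@]2(C)[C@H]1C.[K+]
F5 | step 6 | 8-hydroxy-6-methoxy-4,5-dimethyl-3-[(R)-1-(2,4,6-triisopropylphenyl)ethoxy]-cis-decal-1-en-7-one (either C8 epimer) | C[C@H](c1c(C(C)C)cc(C(C)C)cc1C(C)C)O[C@H]1C=C[C@@H]2CC(O)C(=O)[C@H](OC)[C@]2(C)[C@H]1C
F6 | step 6 | 1,2-dihydro derivative of F5 | C[C@H](c1c(C(C)C)cc(C(C)C)cc1C(C)C)O[C@H]1CC[C@@H]2CC(O)C(=O)[C@H](OC)[C@]2(C)[C@H]1C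
F7 | step 6 | 3,7-dihydroxy-4,5-dimethyl-cis-decal-6-en-8-one (diosphenol; ring centres as in the target) | O[C@H]1CC[C@@H]2CC(=O)C(O)=C[C@]2(C)[C@H]1C
F8 | step 9 | (1-methoxy-1-oxopropan-2-yl)zinc bromide | COC(=O)C(C)[Zn]Br
F9 | step 9 | methyl (11S)-3β-hydroxy-8-oxo-10βH-eremophil-6-en-12-oate | O[C@H]1CC[C@@H]2CC(=O)C([C@H](C)C(=O)OC)=C[C@]2(C)[C@H]1C
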